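**Plan**

1. Numbering: ring B = C1–C6 (C2 Cl; C3 Me and Br), spiro C6, ring A = C6–C11 (C7=C14H2, C10 Br, C11 gem-dimethyl). The retrosynthesis cuts C6–C11 first (opens ring A), then C7–C14 (allylsilane from an enol triflate), C8–C9 (enolate alkylation), the C3–Br and C2–Cl bonds (back to an epoxide and an alkene) and the two ring-B bonds of a Diels–Alder adduct.
2. Enabling feature: the C10 bromine sits next to the gem-dimethyl carbon C11, which is bonded to the spiro carbon C6, itself allylic to the exocyclic C7=C14 bond of ring A. This Br–C10–C11–C6–C7=C14 array is the retron of a bromonium-opened cation–olefin closure ended by an allylsilane.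
3. Forward: ring B arises first (isoprene + butynone), the C9–C11 unit is joined as an enantioenriched bromochloride triflate, ring B is halogenated while still monocyclic, and ring A with the spiro centre is closed in the last step.
4. Stereochemistry: C10 from a catalytic enantioselective bromochlorination of prenol; C2 and C3 from a Shi epoxidation, anti chloride opening and retentive bromide substitution; C6 from the Z geometry of the allylsilane (fixed by conjugate reduction of the s-trans enone) passed on through a chair transition state.

Key step: step 10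

Assumption: the titanium-mediated bromochlorination of prenol is taken to put bromine on C2 and chlorine on the tertiary C3 of the butanol, and the facial sense of the Shi epoxidation is assigned by analogy with 1-substituted cyclohexenes.

**Step 1**
Reactants: 1 prenol (3-methylbut-2-en-1-ol)
Product: 2 (S)-2-bromo-3-chloro-3-methylbutan-1-ol
Conditions: NBS, ClTi(OiPr)3, chiral tridentate Schiff-base ligand (salicylaldimine of a 1,2-amino alcohol, the enantiomer leading to the S product, 20 mol %), hexanes, −20 °C
Reagents that add atoms: N-bromosuccinimide, O=C1CCC(=O)N1Br; chlorotitanium triisopropoxide, CC(C)O[Ti](Cl)(OC(C)C)OC(C)C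
Why: Titanium-mediated catalytic enantioselective bromochlorination of an allylic alcohol: the alkoxide-bound alkene is brominated at the future C10 inside the chiral Schiff-base complex and chloride is delivered anti from titanium to the tertiary carbon (future C11), so the ligand enantiomer sets the S configuration at C10.

**Step 2**
Reactants: 2 (S)-2-bromo-3-chloro-3-methylbutan-1-ol
Product: 3 (S)-2-bromo-3-chloro-3-methylbutyl trifluoromethanesulfonate
Conditions: Tf2O, 2,6-lutidine, CH2Cl2, −78 °C
Reagents that add atoms: triflic anhydride, O=S(=O)(OS(=O)(=O)C(F)(F)F)C(F)(F)F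
Why: Triflate formation on the primary alcohol at low temperature gives an electrophile reactive enough for a β-branched SN2 alkylation while leaving the vicinal bromochloride and C10 untouched.

**Step 3**
Reactants: 4 isoprene (2-methylbuta-1,3-diene); 5 but-3-yn-2-one
Product: 6 1-(4-methylcyclohexa-1,4-dien-1-yl)ethan-1-one
Conditions: AlCl3 (10 mol %), CH2Cl2, 0 °C
Reagents that add atoms: none
Why: Lewis acid-catalysed Diels–Alder reaction of the 2-substituted diene with the ynone gives the para 1,4-cyclohexadiene, so the methyl group ends para to the acyl-bearing C6 and the conjugated C5=C6 bond lies on the ring arm that leads to the methyl-bearing C3.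

**Step 4**
Reactants: 6 1-(4-methylcyclohexa-1,4-dien-1-yl)ethan-1-one; 3 (S)-2-bromo-3-chloro-3-methylbutyl trifluoromethanesulfonate
Product: 8 (4S)-4-bromo-5-chloro-5-methyl-1-(4-methylcyclohexa-1,4-dien-1-yl)hexan-1-one, via lithium dienolate 7 (not isolated)
Conditions: LDA, THF, −78 °C; then 3, −78 to −40 °C
Reagents that add atoms: none
Why: Kinetic deprotonation of the methyl ketone at its α′ methyl group gives the cross-conjugated lithium enolate, and SN2 alkylation by the primary triflate forms the C8–C9 bond without touching C10 (enolate alkylation).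

**Step 5**
Reactants: 8 (4S)-4-bromo-5-chloro-5-methyl-1-(4-methylcyclohexa-1,4-dien-1-yl)hexan-1-one
Product: 9 (4S)-4-bromo-5-chloro-5-methyl-1-[(1S,6R)-6-methyl-7-oxabicyclo[4.1.0]hept-3-en-3-yl]hexan-1-one
Conditions: L-fructose-derived ketone catalyst of the Shi epoxidation (enantiomer of the usual D-fructose ketone, 30 mol %), KHSO5 (as Oxone), K2CO3, Bu4NHSO4, MeCN–CH2(OMe)2–aqueous buffer, 0 °C
Reagents that add atoms: potassium peroxymonosulfate, [K+].[O-]S(=O)(=O)OO
Why: Shi epoxidation: the chiral dioxirane attacks only the electron-rich trisubstituted C2=C3 bond (the conjugated C5=C6 bond is inert to an electrophilic oxidant) through the spiro transition state, and the L-fructose-derived ketone, which takes the face opposite to that taken by the D-fructose catalyst on 1-substituted cyclohexenes, sets C2 and C3.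

**Step 6**
Reactants: 9 (4S)-4-bromo-5-chloro-5-methyl-1-[(1S,6R)-6-methyl-7-oxabicyclo[4.1.0]hept-3-en-3-yl]hexan-1-one
Product: 10 (4S)-4-bromo-5-chloro-1-[(4R,5R)-5-chloro-4-hydroxy-4-methylcyclohex-1-en-1-yl]-5-methylhexan-1-one
Conditions: Li2CuCl4, THF, rt; aqueous work-up
Reagents that add atoms: dilithium tetrachlorocuprate, [Li+].[Li+].[Cu+2].[Cl-].[Cl-].[Cl-].[Cl-]
Why: SN2-type opening of the trisubstituted epoxide by the soft chlorocuprate nucleophile occurs at the less hindered secondary carbon C2 with inversion, giving the trans chlorohydrin and leaving the tertiary C3–O bond intact.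

**Step 7**
Reactants: 10 (4S)-4-bromo-5-chloro-1-[(4R,5R)-5-chloro-4-hydroxy-4-methylcyclohex-1-en-1-yl]-5-methylhexan-1-one
Product: 11 (4S)-4-bromo-1-[(4R,5R)-4-bromo-5-chloro-4-methylcyclohex-1-en-1-yl]-5-chloro-5-methylhexan-1-one
Conditions: Me3SiBr, CH2Cl2, −20 to 0 °C; NaHCO3 work-up
Reagents that add atoms: bromotrimethylsilane, C[Si](C)(C)Br
Why: SN1 substitution of the tertiary alcohol under neighbouring-group control: the vicinal chlorine, anti to the leaving oxygen in the half-chair, bridges or shields its own face of the C3 cation, so bromide enters on the face the oxygen left and C3 is formed with retention, trans to chlorine.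

**Step 8**
Reactants: 11 (4S)-4-bromo-1-[(4R,5R)-4-bromo-5-chloro-4-methylcyclohex-1-en-1-yl]-5-chloro-5-methylhexan-1-one
Product: 13 (1Z,4S)-4-bromo-1-[(3R,4R)-4-bromo-3-chloro-4-methylcyclohexylidene]-5-chloro-5-methylhexyl trifluoromethanesulfonate, via lithium enolate 12 (not isolated)
Conditions: LiBH(s-Bu)3, THF, −78 °C; then 2-[N,N-bis(trifluoromethanesulfonyl)amino]-5-chloropyridine, −78 °C
Reagents that add atoms: 2-[N,N-bis(trifluoromethanesulfonyl)amino]-5-chloropyridine, O=S(=O)(N(c1ccc(Cl)cn1)S(=O)(=O)C(F)(F)F)C(F)(F)F
Why: Conjugate reduction of the enone by the hindered borohydride followed by O-triflation of the regiodefined lithium enolate: hydride adds to C5 of the preferred s-trans enone, which puts the enolate oxygen trans to C5 (cis to C1) and the chain carbon C8 cis to C5, and the triflate freezes this Z geometry.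

**Step 9**
Reactants: 13 (1Z,4S)-4-bromo-1-[(3R,4R)-4-bromo-3-chloro-4-methylcyclohexylidene]-5-chloro-5-methylhexyl trifluoromethanesulfonate
Product: 14 [(2Z,5S)-5-bromo-2-[(3R,4R)-4-bromo-3-chloro-4-methylcyclohexylidene]-6-chloro-6-methylheptyl]trimethylsilane
Conditions: Me3SiCH2MgCl, Pd(PPh3)4 (5 mol %), THF, 0 °C to rt
Reagents that add atoms: (trimethylsilylmethyl)magnesium chloride, C[Si](C)(C)C[Mg]Cl
Why: Kumada coupling of the enol triflate: oxidative addition of zerovalent palladium occurs at the C(sp2)–O bond in preference to the unactivated alkyl halides and the coupling retains the double-bond geometry, so CH2SiMe3 (C14) ends cis to C1 and the tether cis to C5.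

**Step 10**
Reactants: 14 [(2Z,5S)-5-bromo-2-[(3R,4R)-4-bromo-3-chloro-4-methylcyclohexylidene]-6-chloro-6-methylheptyl]trimethylsilane
Product: 16 (4S,6R,8R,9R)-4,9-dibromo-8-chloro-5,5,9-trimethyl-1-methylidenespiro[5.5]undecane, via bromonium ion 15 (not isolated)
Conditions: (CF3)2CHOH, 2,6-di-tert-butylpyridine, 0 °C to rt
Reagents that add atoms: none
Why: In the ionising, weakly nucleophilic solvent the tertiary C11–Cl bond is heterolysed with anchimeric help from the anti C10 bromine to give the configurationally defined bromonium ion 15, which the γ-carbon C6 of the allylsilane opens at C11 with inversion while the β-silyl cation at C7 loses Me3Si+ to chloride and leaves the exocyclic C7=C14 bond. The closest known reaction type is the bromonium-initiated cation–olefin (polyene-type) cyclisation set off by solvolysis of an enantioenriched vicinal bromochloride, the same C6–C11 construction as the bromonium cyclisation of γ-bisabolene-type dienes to 10-bromochamigrenes, here ended by an allylsilane in the SE2′ sense. Ring A (C6–C11) closes in the 6-endo mode with respect to the C6=C7 bond, with endo, Markovnikov opening of the three-membered bromonium ring at its tertiary carbon. The only new stereocentre, the spiro carbon C6, is controlled by the Z geometry of the allylsilane read through a chair transition state in which the C10–Br bond is equatorial and anti to the forming C6–C11 bond, so that C5 (cis to the tether) becomes axial and C1 (cis to C14) equatorial on ring A; C10 is not touched because bromine stays on it, and C2 and C3 are spectators. The step needs (a) ionisation of the chain chloride and not of the ring C3–Br bond, secured because only the chain halide has an anti bromine to assist while the ring bromide is deactivated by its β-chlorine, (b) bond formation at C6 and not at C14, secured by the allylsilane polarisation, and (c) closure through the ring-B chair with both halogens equatorial, whose extra strain should be the smaller penalty because the other face of C6 can only be reached through a ring-A boat. The hindered pyridine takes up acid so that the exocyclic alkene and the tertiary bromide of the product are not exposed to it.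

**Compound list**

1 | prenol (3-methylbut-2-en-1-ol) | CC(C)=CCO | starting material
2 | (S)-2-bromo-3-chloro-3-methylbutan-1-ol | OC[C@H](Br)C(C)(C)Cl | intermediate
3 | (S)-2-bromo-3-chloro-3-methylbutyl trifluoromethanesulfonate | O=S(=O)(OC[C@H](Br)C(C)(C)Cl)C(F)(F)F | intermediate
4 | isoprene (2-methylbuta-1,3-diene) | C=CC(C)=C | starting material
5 | but-3-yn-2-one | CC(=O)C#C | starting material
6 | 1-(4-methylcyclohexa-1,4-dien-1-yl)ethan-1-one | CC(=O)C1=CCC(C)=CC1 | intermediate
7 | lithium 1-(4-methylcyclohexa-1,4-dien-1-yl)ethen-1-olate (formed in the flask, not isolated) | [Li]OC(=C)C1=CCC(C)=CC1 | intermediate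
8 | (4S)-4-bromo-5-chloro-5-methyl-1-(4-methylcyclohexa-1,4-dien-1-yl)hexan-1-one | O=C(CC[C@H](Br)C(C)(C)Cl)C1=CCC(C)=CC1 | intermediate
9 | (4S)-4-bromo-5-chloro-5-methyl-1-[(1S,6R)-6-methyl-7-oxabicyclo[4.1.0]hept-3-en-3-yl]hexan-1-one | O=C(CC[C@H](Br)C(C)(C)Cl)C1=CC[C@@]2(C)O[C@H]2C1 | intermediate
10 | (4S)-4-bromo-5-chloro-1-[(4R,5R)-5-chloro-4-hydroxy-4-methylcyclohex-1-en-1-yl]-5-methylhexan-1-one | O=C(CC[C@H](Br)C(C)(C)Cl)C1=CC[C@@](C)(O)[C@H](Cl)C1 | intermediate
11 | (4S)-4-bromo-1-[(4R,5R)-4-bromo-5-chloro-4-methylcyclohex-1-en-1-yl]-5-chloro-5-methylhexan-1-one | O=C(CC[C@H](Br)C(C)(C)Cl)C1=CC[C@@](C)(Br)[C@H](Cl)C1 | intermediate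
12 | lithium (1Z,4S)-4-bromo-1-[(3R,4R)-4-bromo-3-chloro-4-methylcyclohexylidene]-5-chloro-5-methylhexan-1-olate (formed in the flask, not isolated) | [Li]O/C(CC[C@H](Br)C(C)(C)Cl)=C1/CC[C@@](C)(Br)[C@H](Cl)C1 | intermediate
13 | (1Z,4S)-4-bromo-1-[(3R,4R)-4-bromo-3-chloro-4-methylcyclohexylidene]-5-chloro-5-methylhexyl trifluoromethanesulfonate | O=S(=O)(O/C(CC[C@H](Br)C(C)(C)Cl)=C1/CC[C@@](C)(Br)[C@H](Cl)C1)C(F)(F)F | intermediate
14 | [(2Z,5S)-5-bromo-2-[(3R,4R)-4-bromo-3-chloro-4-methylcyclohexylidene]-6-chloro-6-methylheptyl]trimethylsilane | C[Si](C)(C)C/C(CC[C@H](Br)C(C)(C)Cl)=C1/CC[C@@](C)(Br)[C@H](Cl)C1 | intermediate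
15 | bromonium ion (2,2-dimethylbromiranium bridging C10 and C11 of 14 after loss of chloride, chloride as counter-ion; formed in the flask, not isolated) | C[Si](C)(C)C/C(CC[C@@H]2[Br+]C2(C)C)=C1/CC[C@@](C)(Br)[C@H](Cl)C1.[Cl-] | intermediate
16 | (4S,6R,8R,9R)-4,9-dibromo-8-chloro-5,5,9-trimethyl-1-methylidenespiro[5.5]undecane | C=C1CC[C@H](Br)C(C)(C)[C@@]12CC[C@@](C)(Br)[C@H](Cl)C2 | target

**Step count and risks**

Total steps: 10. Longest linear sequence: 9 steps (prenol 1 to 16 through steps 1, 2 and 4–10).

The three steps most likely to fail:

1. Step 10. What may go wrong: ionisation of the ring tertiary C3–Br bond alongside the chain chloride, protodesilylation of the allylsilane by the acidic medium, or loss of facial control at C6 when closure through a ring-A boat onto the ring-B conformer with axial halogens competes. The fallback changes the terminating nucleophile to a silyl enol ether and adds the methylidene carbon last. Setting out from 11, conjugate reduction with LiBH(s-Bu)3 and trapping of the enolate with t-BuMe2SiOTf should give the silyl enol ether tert-butyl{[(1Z,4S)-4-bromo-1-[(3R,4R)-4-bromo-3-chloro-4-methylcyclohexylidene]-5-chloro-5-methylhexyl]oxy}dimethylsilane F1 with the same double-bond geometry. Solvolysis in (CF3)2CHOH buffered with 2,6-di-tert-butylpyridine should then close ring A through the more nucleophilic enol ether to the spiro ketone (4S,6S,8R,9R)-4,9-dibromo-8-chloro-5,5,9-trimethylspiro[5.5]undecan-1-one F2. Petasis methylenation with Cp2TiMe2 (toluene, 65 °C), a non-basic reagent that should spare the tertiary bromide, comes back to the route at 16.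

2. Step 8. What may go wrong: 1,2-reduction of the ketone, hydride attack at a carbon–halogen bond, or erosion of the enolate geometry before it is trapped. The fallback separates reduction from enol formation. Setting out from 11, copper hydride conjugate reduction with [(Ph3P)CuH]6 in wet benzene should give the saturated ketone (4S)-4-bromo-1-[(3R,4R)-4-bromo-3-chloro-4-methylcyclohexyl]-5-chloro-5-methylhexan-1-one F3 (epimers at the acyl-bearing ring carbon, which is planarised again later). Soft enolisation with t-BuMe2SiOTf and Et3N should give the tetrasubstituted silyl enol ethers, from which the Z isomer F1 is separated. F1 is then taken through F2 to 16 as in the first fallback, so the sequence comes back to the route at 16.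

3. Step 7. What may go wrong: loss of a C4 proton from the tertiary cation toward the conjugated dienone, or capture of an unbridged cation from the chlorine face with loss of configuration at C3. The fallback saturates the enone before the substitution. Setting out from 10, conjugate reduction with [(Ph3P)CuH]6 should give the hydroxy ketone (4S)-4-bromo-5-chloro-1-[(3R,4R)-3-chloro-4-hydroxy-4-methylcyclohexyl]-5-methylhexan-1-one F4, in which the equatorial acyl group anchors a chair with hydroxyl and chlorine trans-diaxial and no conjugated elimination channel remains. Me3SiBr should then give F3, which is carried on through F1 and F2 as in the second fallback and comes back to the route at 16.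

**Further compounds**

F1 | step 10 | tert-butyl{[(1Z,4S)-4-bromo-1-[(3R,4R)-4-bromo-3-chloro-4-methylcyclohexylidene]-5-chloro-5-methylhexyl]oxy}dimethylsilane | CC(C)(C)[Si](C)(C)O/C(CC[C@H](Br)C(C)(C)Cl)=C1/CC[C@@](C)(Br)[C@H](Cl)C1
F2 | step 10 | (4S,6S,8R,9R)-4,9-dibromo-8-chloro-5,5,9-trimethylspiro[5.5]undecan-1-one | O=C1CC[C@H](Br)C(C)(C)[C@@]12CC[C@@](C)(Br)[C@H](Cl)C2
F3 | step 8 | (4S)-4-bromo-1-[(3R,4R)-4-bromo-3-chloro-4-methylcyclohexyl]-5-chloro-5-methylhexan-1-one | O=C(CC[C@H](Br)C(C)(C)Cl)C1CC[C@@](C)(Br)[C@H](Cl)C1
F4 | step 7 | (4S)-4-bromo-5-chloro-1-[(3R,4R)-3-chloro-4-hydroxy-4-methylcyclohexyl]-5-methylhexan-1-one | O=C(CC[C@H](Br)C(C)(C)Cl)C1CC[C@@](C)(O)[C@H](Cl)C1
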